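The C8–C9 bond of the eleven-membered ring C is cut. There the acetoxy carbinol C9 adjoins C8, which carries the exocyclic methylene C19 and is bonded to the ring A methine C7, a 2-methylene-1-ol retron. A chromium/nickel-mediated addition of the alkenyl iodide on C7 to the aldehyde that ends the C1 side chain closes ring C and creates the C9 carbinol in one operation. The precursor is a cis-fused hydrindane (rings A and B) bearing the C7 2-iodovinyl group, the six-carbon aldehyde chain on C1 and the trans C2/C3 diol as bis(triethylsilyl) ether. It is assembled from a methylcyclohexanedione monoketal, a bromoacetal, a silylvinyl bromide and (S)-citronellene.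

Key step: step 20

Labels (trinervitane numbering, used for every compound from 6 on): ring A = C4–C5–C6–C7–C16; ring B = C1–C2–C3–C4–C16–C15; ring C = C1, C14 down to C8, C7, C16, C15. C17 is the methyl on C15, C18 the methyl on C4, C19 the methylene on C8, C20 the methyl on C12. α is the face of C18, β the opposite face. In 6 the carbonyl carbon is C15, the CH= carbon C16, the methyl-bearing carbon C4 and the silyloxy carbon C3.

Assumption: 1, 7, 14 and 20 are bought; racemic 1 suffices because its stereocentre is erased in step 1.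

Step 1
Reactants: 1 7-methyl-1,4-dioxaspiro[4.5]decan-8-one
Product: 3 7-methyl-1,4-dioxaspiro[4.5]dec-6-en-8-one, via silyl enol ether 2 (not isolated)
Conditions: TMSCl, NaI, Et3N, MeCN, 25 °C; then Pd(OAc)2, MeCN, 25 °C
Reagents that add atoms: none
Why: Thermodynamic silylation should give the more substituted enol ether, and its Saegusa–Ito oxidation (β-hydride loss from the ring) then gives the 2-methyl enone.

Step 2
Reactants: 3 7-methyl-1,4-dioxaspiro[4.5]dec-6-en-8-one
Product: 4 (8S)-7-methyl-1,4-dioxaspiro[4.5]dec-6-en-8-ol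
Conditions: (R)-2-methyl-CBS-oxazaborolidine (10 mol %), catecholborane, toluene, −78 °C
Reagents that add atoms: none
Why: Corey–Bakshi–Shibata reduction in which the α-methylalkenyl arm acts as the large group, so the (R)-catalyst should give the (S)-carbinol that becomes C3.

Step 3
Reactants: 4 (8S)-7-methyl-1,4-dioxaspiro[4.5]dec-6-en-8-ol
Product: 5 (8S)-8-(tert-butyldimethylsilyloxy)-7-methyl-1,4-dioxaspiro[4.5]dec-6-ene
Conditions: TBSCl, imidazole, DMF, 25 °C
Reagents that add atoms: tert-butyldimethylsilyl chloride, CC(C)(C)[Si](C)(C)Cl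
Why: Standard silylation of a secondary allylic alcohol, which supplies the bulky group that later directs the conjugate addition.

Step 4
Reactants: 5 (8S)-8-(tert-butyldimethylsilyloxy)-7-methyl-1,4-dioxaspiro[4.5]dec-6-ene
Product: 6 (4S)-4-(tert-butyldimethylsilyloxy)-3-methylcyclohex-2-en-1-one
Conditions: PPTS, acetone–H2O, 25 °C
Reagents that add atoms: water, O
Why: Mild acid hydrolysis of the allylic ketal unmasks the conjugated enone and leaves the hindered silyl ether and its stereocentre untouched.

Step 5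
Reactants: 6 (4S)-4-(tert-butyldimethylsilyloxy)-3-methylcyclohex-2-en-1-one; 7 2-(2-bromoethyl)-1,3-dioxolane
Product: 10 (3S,4S)-4-(tert-butyldimethylsilyloxy)-3-[2-(1,3-dioxolan-2-yl)ethyl]-3-methylcyclohexan-1-one, via Grignard reagent 8 (not isolated), via silyl enol ether 9 (not isolated)
Conditions: 7, Mg, THF, 25 °C; then CuBr·SMe2 (20 mol %), TMSCl, 6, THF, −78 → −30 °C; then K2CO3, MeOH, 0 °C
Reagents that add atoms: none
Why: Copper-catalysed conjugate addition of the Grignard reagent, accelerated by TMSCl, should enter C4 anti to the C3 silyloxy group (held pseudoaxial by allylic strain with the C4 methyl), which sets the quaternary centre with C18 cis to the silyl ether.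

Step 6
Reactants: 10 (3S,4S)-4-(tert-butyldimethylsilyloxy)-3-[2-(1,3-dioxolan-2-yl)ethyl]-3-methylcyclohexan-1-one
Product: 13 (7S,7aS)-7-(tert-butyldimethylsilyloxy)-7a-methyl-1,2,5,6,7,7a-hexahydro-4H-inden-4-one, via keto aldehyde 11 (not isolated), via aldol adduct 12 (not isolated)
Conditions: PPTS, acetone–H2O, 60 °C; then KOH, MeOH, 0 → 25 °C
Reagents that add atoms: none
Why: Acetal hydrolysis and intramolecular aldol condensation (cyclopentene annulation) close ring A between the C16 enolate and the aldehyde C7, and dehydration to the conjugated C16=C7 enone drives the sequence, so no new stereocentre remains.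

Step 7
Reactants: 13 (7S,7aS)-7-(tert-butyldimethylsilyloxy)-7a-methyl-1,2,5,6,7,7a-hexahydro-4H-inden-4-one; 14 (1-bromovinyl)trimethylsilane
Product: 16 cis-fused C15 ketone with 3α-silyloxy 4α-methyl 16α-H and 7β-[1-(trimethylsilyl)vinyl] groups, via Grignard reagent 15 (not isolated)
Conditions: 14, Mg, THF, 50 °C; then CuI (10 mol %), 13, THF, −30 °C; aq NH4Cl, −78 °C
Reagents that add atoms: none
Why: Copper-catalysed conjugate addition to the s-cis alkylidene ketone should bring the alkenyl group to C7 from the β face, opposite the axial C18 and the C3 silyloxy group, and kinetic protonation of the C16 enolate opposite the new bulky C7 group should give the cis ring fusion.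

Step 8
Reactants: 16 cis-fused C15 ketone
Product: 18 C1=C2 enone of the cis-fused C15 ketone, via silyl enol ether 17 (not isolated)
Conditions: LDA, THF, −78 °C; TMSCl; then Pd(OAc)2, MeCN, 25 °C
Reagents that add atoms: none
Why: Kinetic deprotonation takes the C1 methylene and not the hindered ring-fusion methine C16, and Saegusa–Ito oxidation of the enol ether gives the enone without equilibrating C16.

Step 9
Reactants: 18 C1=C2 enone
Product: 19 1-iodo C1=C2 enone
Conditions: I2, pyridine, CH2Cl2, 25 °C
Reagents that add atoms: iodine, II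
Why: α-Iodination of an enone through pyridine addition, iodination of the enolate and elimination, conditions under which the vinylsilane and silyl ether are inert.

Step 10
Reactants: 20 (S)-3,7-dimethylocta-1,6-diene
Product: 22 (4S)-4-methylhex-5-en-1-ol, via aldehyde 21 (not isolated)
Conditions: O3 (1 equiv, Sudan Red 7B as indicator), CH2Cl2–MeOH, −78 °C; then NaBH4, −78 → 25 °C
Reagents that add atoms: ozone, [O-][O+]=O
Why: Ozonolysis with reductive work-up, in which the electron-rich trisubstituted alkene is cleaved faster than the vinyl group and the C12 stereocentre is not touched.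

Step 11
Reactants: 22 (4S)-4-methylhex-5-en-1-ol
Product: 23 tert-butyldimethyl{[(4S)-4-methylhex-5-en-1-yl]oxy}silane
Conditions: TBSCl, imidazole, CH2Cl2, 25 °C
Reagents that add atoms: tert-butyldimethylsilyl chloride, CC(C)(C)[Si](C)(C)Cl
Why: Standard silylation of a primary alcohol.

Step 12
Reactants: 19 1-iodo C1=C2 enone; 23 tert-butyldimethyl{[(4S)-4-methylhex-5-en-1-yl]oxy}silane
Product: 25 1-alkyl C1=C2 enone carrying the C14–C9 chain, via alkylborane 24 (not isolated)
Conditions: 23, 9-BBN, THF, 25 °C; then 19, Pd(dppf)Cl2 (5 mol %), AsPh3, Cs2CO3, DMF–H2O, 25 °C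
Reagents that add atoms: none
Why: Anti-Markovnikov hydroboration of the vinyl group and B-alkyl Suzuki–Miyaura coupling with the α-iodoenone form the C1–C14 bond under mild base.

Step 13
Reactants: 25 1-alkyl C1=C2 enone
Product: 26 tertiary allylic alcohol with methyl C17 and hydroxyl on C15
Conditions: MeLi, CeCl3, THF, −78 °C; aq NH4Cl
Reagents that add atoms: methyllithium, [Li]C
Why: 1,2-Addition of the methylcerium reagent to the enone carbonyl installs C17, and the configuration of the carbinol is irrelevant because C15 becomes sp2 in step 14.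

Step 14
Reactants: 26 tertiary allylic alcohol
Product: 27 C2 enone with tetrasubstituted C1=C15 alkene
Conditions: C5H5NH[CrO3Cl] (pyridinium chlorochromate), 4 Å molecular sieves, CH2Cl2, 25 °C
Reagents that add atoms: none
Why: Babler–Dauben oxidative transposition, in which the tertiary chromate ester shifts to C2 by a [3,3] process and is oxidised to the ketone.

Step 15
Reactants: 27 C2 enone
Product: 28 C2 enone with 7β-(1-iodovinyl) group
Conditions: N-iodosuccinimide, MeCN–ClCH2CN (4:1), 0 → 25 °C
Reagents that add atoms: N-iodosuccinimide, O=C1CCC(=O)N1I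
Why: ipso-Iododesilylation of the 1,1-disubstituted vinylsilane gives the 2-iodoalkene, and the only other alkene is the electron-poor enone.

Step 16
Reactants: 28 C2 enone with 7β-(1-iodovinyl) group
Product: 29 3α,9-dihydroxy C2 enone
Conditions: HF·pyridine, pyridine, THF, 0 → 25 °C
Reagents that add atoms: none
Why: Fluoride-mediated desilylation under non-basic conditions frees the primary C9 and the α-keto C3 hydroxyls without enolising C3 or C16.

Step 17
Reactants: 29 3α,9-dihydroxy C2 enone
Product: 30 2β,3α,9-triol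
Conditions: Me4NBH(OAc)3, MeCN–AcOH (1:1), −30 → 0 °C
Reagents that add atoms: none
Why: Evans–Saksena hydroxyl-directed reduction, in which the α-face C3 hydroxyl binds the borohydride and delivers hydride to the same face of the C2 ketone, so the new C2 hydroxyl should be β and trans to the C3 hydroxyl.

Step 18
Reactants: 30 2β,3α,9-triol
Product: 31 tris(triethylsilyl) ether
Conditions: Et3SiOTf, 2,6-lutidine, CH2Cl2, −78 → 0 °C
Reagents that add atoms: triethylsilyl trifluoromethanesulfonate, CC[Si](CC)(CC)OS(=O)(=O)C(F)(F)F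
Why: Silyl triflate silylation covers all three hydroxyls, and triethylsilyl is chosen because the hindered C3 and allylic C2 ethers can be cleaved at the end by mild fluoride that spares the acetate.

Step 19
Reactants: 31 tris(triethylsilyl) ether
Product: 32 seco iodoalkene aldehyde with 2β,3α-bis(triethylsilyloxy) groups
Conditions: (COCl)2, DMSO, CH2Cl2, −78 → −30 °C; Et3N, −78 → 0 °C
Reagents that add atoms: none
Why: Under Swern conditions a primary triethylsilyl ether is cleaved by the chlorosulfonium salt and oxidised directly to the aldehyde, a known selectivity over secondary triethylsilyl ethers.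

Step 20
Reactants: 32 seco iodoalkene aldehyde
Product: 33 tricyclic (9S)-alcohol 2β,3α-bis(triethylsilyloxy)trinervita-1(15),8(19)-dien-9-ol
Conditions: CrCl2 (15 equiv), NiCl2 (0.15 equiv), degassed DMSO, 25 °C, 32 added by syringe pump over 12 h, final 1 mM
Reagents that add atoms: none
Why: Oxidative addition of the C8–I bond to zerovalent nickel (formed from NiCl2 by CrCl2) is followed by nickel-to-chromium exchange, and the resulting alkenyl–CrCl2 species (trivalent chromium) attacks the C9 aldehyde. The closest known reaction type is the Nozaki–Hiyama–Kishi macrocyclisation of 2-iodoalkene aldehydes to medium and large carbocycles bearing a 2-methylene carbinol. Ring C (eleven atoms) closes in the exo mode at the carbonyl carbon, and slow addition to a dilute reagent solution keeps intermolecular coupling slow. The new C9 stereocentre is controlled by the conformation of the closing ring, in which the cis-fused hydrindane and the C1=C15 alkene hold the C7 alkenyl arm and the C1 chain close together; the (9S) result is hoped for but not secured. The step needs attack at the aldehyde only, which the carbonyl-selective, non-basic organochromium reagent provides, so that the tetrasubstituted alkene, the silyl ethers and the ring-fusion centres stay intact.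

Step 21
Reactants: 33 tricyclic (9S)-alcohol
Product: 34 tricyclic 9-acetate bis(triethylsilyl) ether
Conditions: Ac2O, DMAP, pyridine, CH2Cl2, 0 → 25 °C
Reagents that add atoms: acetic anhydride, CC(=O)OC(C)=O
Why: DMAP-catalysed acylation of the only free hydroxyl, with retention at C9.

Step 22
Reactants: 34 tricyclic 9-acetate bis(triethylsilyl) ether
Product: 35 target (9S)-9-acetoxytrinervita-1(15),8(19)-diene-2β,3α-diol
Conditions: HF·pyridine, pyridine, THF, 0 °C
Reagents that add atoms: none
Why: Buffered fluoride desilylation removes both secondary triethylsilyl ethers while the allylic acetate, both alkenes and all stereocentres are unaffected.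

Compound list
1 | 7-methyl-1,4-dioxaspiro[4.5]decan-8-one (racemic) | CC1CC2(CCC1=O)OCCO2 | starting material
2 | trimethyl[(7-methyl-1,4-dioxaspiro[4.5]dec-7-en-8-yl)oxy]silane | CC1=C(O[Si](C)(C)C)CCC2(C1)OCCO2 | intermediate
3 | 7-methyl-1,4-dioxaspiro[4.5]dec-6-en-8-one | CC1=CC2(CCC1=O)OCCO2 | intermediate
4 | (8S)-7-methyl-1,4-dioxaspiro[4.5]dec-6-en-8-ol | O[C@H]1CCC2(C=C1C)OCCO2 | intermediate
5 | (8S)-8-(tert-butyldimethylsilyloxy)-7-methyl-1,4-dioxaspiro[4.5]dec-6-ene | CC(C)(C)[Si](C)(C)O[C@H]1CCC2(C=C1C)OCCO2 | intermediate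
6 | (4S)-4-(tert-butyldimethylsilyloxy)-3-methylcyclohex-2-en-1-one | O=C1C=C(C)[C@@H](O[Si](C)(C)C(C)(C)C)CC1 | intermediate
7 | 2-(2-bromoethyl)-1,3-dioxolane | BrCCC1OCCO1 | starting material
8 | [2-(1,3-dioxolan-2-yl)ethyl]magnesium bromide | Br[Mg]CCC1OCCO1 | intermediate
9 | trimethylsilyl enol ether of 10 (C15=C16 enol ether) | C[Si](C)(C)OC1=C[C@](C)(CCC2OCCO2)[C@@H](O[Si](C)(C)C(C)(C)C)CC1 | intermediate
10 | (3S,4S)-4-(tert-butyldimethylsilyloxy)-3-[2-(1,3-dioxolan-2-yl)ethyl]-3-methylcyclohexan-1-one (C18 cis to the silyloxy group) | O=C1C[C@](C)(CCC2OCCO2)[C@@H](O[Si](C)(C)C(C)(C)C)CC1 | intermediate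
11 | 3-[2-(tert-butyldimethylsilyloxy)-1-methyl-5-oxocyclohexyl]propanal, configuration as in 10 | O=C1C[C@](C)(CCC=O)[C@@H](O[Si](C)(C)C(C)(C)C)CC1 | intermediate
12 | bicyclic aldol adduct, 7-hydroxy C15 ketone (C7 and C16 epimers) | O=C1CC[C@H](O[Si](C)(C)C(C)(C)C)[C@@]2(C)CCC(O)C12 | intermediate
13 | (7S,7aS)-7-(tert-butyldimethylsilyloxy)-7a-methyl-1,2,5,6,7,7a-hexahydro-4H-inden-4-one (C15 ketone, C16=C7 alkene, 3α-silyloxy, 4α-methyl) | O=C1CC[C@H](O[Si](C)(C)C(C)(C)C)[C@@]2(C)CCC=C12 | intermediate
14 | (1-bromovinyl)trimethylsilane | C=C(Br)[Si](C)(C)C | starting material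
15 | [1-(trimethylsilyl)vinyl]magnesium bromide | C=C([Mg]Br)[Si](C)(C)C | intermediate
16 | cis-fused C15 ketone: 3α-(tert-butyldimethylsilyloxy), 4α-methyl, 16α-H, 7β-[1-(trimethylsilyl)vinyl] | O=C1CC[C@H](O[Si](C)(C)C(C)(C)C)[C@@]2(C)CC[C@@H](C(=C)[Si](C)(C)C)[C@@H]12 | intermediate
17 | C15 trimethylsilyl enol ether of 16 (C15=C1) | C[Si](C)(C)OC1=CC[C@H](O[Si](C)(C)C(C)(C)C)[C@@]2(C)CC[C@@H](C(=C)[Si](C)(C)C)[C@@H]12 | intermediate
18 | C1=C2 enone of 16 (C15 ketone) | O=C1C=C[C@H](O[Si](C)(C)C(C)(C)C)[C@@]2(C)CC[C@@H](C(=C)[Si](C)(C)C)[C@@H]12 | intermediate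
19 | 1-iodo derivative of enone 18 | O=C1C(I)=C[C@H](O[Si](C)(C)C(C)(C)C)[C@@]2(C)CC[C@@H](C(=C)[Si](C)(C)C)[C@@H]12 | intermediate
20 | (S)-3,7-dimethylocta-1,6-diene ((S)-citronellene) | C=C[C@@H](C)CCC=C(C)C | starting material
21 | (4S)-4-methylhex-5-enal | C=C[C@@H](C)CCC=O | intermediate
22 | (4S)-4-methylhex-5-en-1-ol | C=C[C@@H](C)CCCO | intermediate
23 | tert-butyldimethyl{[(4S)-4-methylhex-5-en-1-yl]oxy}silane | C=C[C@@H](C)CCCO[Si](C)(C)C(C)(C)C | intermediate
24 | B-alkyl-9-borabicyclo[3.3.1]nonane from 23 (boron on C14) | C[C@H](CCB1C2CCCC1CCC2)CCCO[Si](C)(C)C(C)(C)C | intermediate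
25 | enone 18 carrying on C1 the 6-(tert-butyldimethylsilyloxy)-3-methylhexyl chain (C14–C9, C20 on C12) | O=C1C(CC[C@@H](C)CCCO[Si](C)(C)C(C)(C)C)=C[C@H](O[Si](C)(C)C(C)(C)C)[C@@]2(C)CC[C@@H](C(=C)[Si](C)(C)C)[C@@H]12 | intermediate
26 | tertiary allylic alcohol: 15-hydroxy-15-methyl, C1=C2 alkene (C15 epimers) | CC1(O)C(CC[C@@H](C)CCCO[Si](C)(C)C(C)(C)C)=C[C@H](O[Si](C)(C)C(C)(C)C)[C@@]2(C)CC[C@@H](C(=C)[Si](C)(C)C)[C@@H]12 | intermediate
27 | C2 enone: C1=C15 alkene with C17, 3α-(tert-butyldimethylsilyloxy), 7β-[1-(trimethylsilyl)vinyl], silylated C9 chain | O=C1C(CC[C@@H](C)CCCO[Si](C)(C)C(C)(C)C)=C(C)[C@@H]2[C@H](C(=C)[Si](C)(C)C)CC[C@]2(C)[C@H]1O[Si](C)(C)C(C)(C)C | intermediate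
28 | C2 enone 27 with 7β-(1-iodovinyl) in place of the silylvinyl group | O=C1C(CC[C@@H](C)CCCO[Si](C)(C)C(C)(C)C)=C(C)[C@@H]2[C@H](C(I)=C)CC[C@]2(C)[C@H]1O[Si](C)(C)C(C)(C)C | intermediate
29 | 3α,9-dihydroxy C2 enone with 7β-(1-iodovinyl) | O=C1C(CC[C@@H](C)CCCO)=C(C)[C@@H]2[C@H](C(I)=C)CC[C@]2(C)[C@H]1O | intermediate
30 | 2β,3α,9-triol with C1=C15 alkene and 7β-(1-iodovinyl) | OCCC[C@H](C)CCC1=C(C)[C@@H]2[C@H](C(I)=C)CC[C@]2(C)[C@@H](O)[C@@H]1O | intermediate
31 | 2β,3α,9-tris(triethylsilyl) ether of 30 | CC[Si](CC)(CC)OCCC[C@H](C)CCC1=C(C)[C@@H]2[C@H](C(I)=C)CC[C@]2(C)[C@@H](O[Si](CC)(CC)CC)[C@@H]1O[Si](CC)(CC)CC | intermediate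
32 | seco iodoalkene aldehyde: C9 aldehyde, 7β-(1-iodovinyl), 2β,3α-bis(triethylsilyloxy) | O=CCC[C@H](C)CCC1=C(C)[C@@H]2[C@H](C(I)=C)CC[C@]2(C)[C@@H](O[Si](CC)(CC)CC)[C@@H]1O[Si](CC)(CC)CC | intermediate
33 | (9S)-2β,3α-bis(triethylsilyloxy)trinervita-1(15),8(19)-dien-9-ol | C=C1[C@@H](O)CC[C@H](C)CCC2=C(C)[C@@H]3[C@H]1CC[C@]3(C)[C@@H](O[Si](CC)(CC)CC)[C@@H]2O[Si](CC)(CC)CC | intermediate
34 | (9S)-9-acetoxy-2β,3α-bis(triethylsilyloxy)trinervita-1(15),8(19)-diene | C=C1[C@@H](OC(C)=O)CC[C@H](C)CCC2=C(C)[C@@H]3[C@H]1CC[C@]3(C)[C@@H](O[Si](CC)(CC)CC)[C@@H]2O[Si](CC)(CC)CC | intermediate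
35 | (9S)-9-acetoxytrinervita-1(15),8(19)-diene-2β,3α-diol (CNP0192310.1) | C=C1[C@@H](OC(C)=O)CC[C@H](C)CCC2=C(C)[C@@H]3[C@H]1CC[C@]3(C)[C@@H](O)[C@@H]2O | target

Total step count: 22. Longest linear sequence: 20 steps (steps 1–9 and 12–22, from 1); steps 10 and 11 make the chain fragment.

Steps most likely to fail

Step 20. The closing ring may present the wrong aldehyde face, so that the C9 epimer predominates, or the slow medium-ring closure may lose out to intermolecular coupling. The fallback for the stereochemical failure sets out from 33 as it is obtained, mixed with the (9R)-alcohol F1. The mixture would be oxidised with Dess–Martin periodinane to the macrocyclic α-methylene ketone F2. This enone would then be reduced under reagent control with (R)-2-methyl-CBS-oxazaborolidine and catecholborane, the alkenyl arm acting as the large group, which should return the route to 33.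

Step 7. Protonation of the ring-fusion enolate may occur from the wrong face, or C16 may epimerise later, because the bulky silylvinyl group cis to C15 erodes the preference for the cis fusion. The fallback sets out from 13 and uses a small, linear two-carbon group. Conjugate addition of the alane Et2AlC≡CSiMe3 (from trimethylsilylacetylene, n-BuLi and Et2AlCl) to the s-cis alkylidene ketone should give the 7β-(trimethylsilylethynyl) ketone F3. K2CO3 in MeOH would remove the alkynyl silyl group and let C16 settle in the cis-fused form, which an ethynyl group should not disfavour, giving the 7β-ethynyl ketone F4. Ruthenium-catalysed Markovnikov hydrosilylation of F4 ([Cp*Ru(MeCN)3]PF6, trimethylsilane, CH2Cl2) should then return the route to 16.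

Step 14. The [3,3] shift of the hindered tertiary chromate ester may be slow, so that elimination or epoxidation of the allylic alcohol competes. The fallback sets out from 26 and separates transposition from oxidation. Catalytic O3ReOSiPh3 in Et2O at 0 °C should isomerise 26 to the secondary C2 allylic alcohol F5, favoured by its tetrasubstituted alkene. Dess–Martin oxidation of F5 would return the route to 27.

Further compounds
F1 | step 20 | (9R)-2β,3α-bis(triethylsilyloxy)trinervita-1(15),8(19)-dien-9-ol (C9 epimer of 33) | C=C1[C@H](O)CC[C@H](C)CCC2=C(C)[C@@H]3[C@H]1CC[C@]3(C)[C@@H](O[Si](CC)(CC)CC)[C@@H]2O[Si](CC)(CC)CC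
F2 | step 20 | 2β,3α-bis(triethylsilyloxy)trinervita-1(15),8(19)-dien-9-one | C=C1C(=O)CC[C@H](C)CCC2=C(C)[C@@H]3[C@H]1CC[C@]3(C)[C@@H](O[Si](CC)(CC)CC)[C@@H]2O[Si](CC)(CC)CC
F3 | step 7 | cis-fused C15 ketone with 7β-(trimethylsilylethynyl), 3α-(tert-butyldimethylsilyloxy), 4α-methyl | O=C1CC[C@H](O[Si](C)(C)C(C)(C)C)[C@@]2(C)CC[C@@H](C#C[Si](C)(C)C)[C@@H]12
F4 | step 7 | cis-fused C15 ketone with 7β-ethynyl, 3α-(tert-butyldimethylsilyloxy), 4α-methyl | O=C1CC[C@H](O[Si](C)(C)C(C)(C)C)[C@@]2(C)CC[C@@H](C#C)[C@@H]12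
F5 | step 14 | secondary C2 allylic alcohol with C1=C15 alkene (C2 epimers), otherwise as 27 | OC1C(CC[C@@H](C)CCCO[Si](C)(C)C(C)(C)C)=C(C)[C@@H]2[C@H](C(=C)[Si](C)(C)C)CC[C@]2(C)[C@H]1O[Si](C)(C)C(C)(C)C
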